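The readings were generated by integration for substances that don't exist, and the scatter is random.

In this flask, the south-west run, the electrophile has lost 13.0% by 10.0 s, more than the 5.00% of nucleophile dosed by then, and product reads 0%, so this early loss is laid to the protic impurity.

| flask | electrophile | nucleophile | protic impurity | remark | time |
|---|---|---|---|---|---|
| south-west | 0.50 M | 0.90 equiv (fed, over 3.0 min) | 0.15 M | the very flask that is asked about, followed so far |  |
| north-west | 0.50 M | 0.90 equiv (fed, over 3.0 min) | 0.22 M | run made earlier |  |
| flask | 0.50 M | 0.900 equiv (fed, over 3.0 min) | 0.150 M |  | 3.0 min |

| run | time / s | electrophile / % | product / % |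
|---|---|---|---|
| south-west | 10.0 | 87 | 0 |
| south-west | 15.0 | 77 | 3 |
| south-west | 20.0 | 78 | 0 |
| south-west | 30.0 | 73 | 1 |
| south-west | 40.0 | 72 | 0 |
| north-west | 12.0 | 77 | 4 |
| north-west | 30.0 | 65 | 1 |
| north-west | 60.0 | 56 | 0 |
| north-west | 90.0 | 49 | 4 |
| north-west | 120 | 46 | 6 |

(readings scatter by 2 percentage points)

- what was read earlier has a scatter of 2 percentage points, one standard deviation
- what has gone from electrophile into another species counts as reacted, even if it can come back
- the earlier runs do not show how much of nucleophile is bound; that part of a forecast is a guess
- a reading or a percentage of product counts all its forms, free or not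
- a reading of electrophile is of its free form alone

- part of the electrophile that has reacted at 3.0 min
- share of the unused nucleophile that is free and not bound as protonated nucleophile, at 3.0 min

If each protic impurity takes one electrophile, the fast loss ends when the impurity, the limiting reagent of that loss, is used up. This flask's impurity toll is 30.0%: c(protic impurity) over c(electrophile), the part of the electrophile charged that the impurity can take. The readings bear this out within their scatter of 2 percentage points: this flask has lost 28.0% at 40.0 s, and the north-west run, whose toll is 44.0%, has lost 44.0% at 60.0 s. Past that point the north-west electrophile drifts down by 10 points up to 120 s. Carrying this drift at the same speed from 60.0 s to 3.0 min and adding it to the toll gives a rough 50.0% reacted in this flask. The free share of nucleophile cannot be reckoned here, as the readings do not show what is bound.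

The forecast gives 50% reacted and 65% free, and of the second figure it says: “If about 0.12 M is bound, about 65% is free, which is a guess.”

    electrophile + nucleophile → acid set free + product (k = 0.00940 M⁻¹ s⁻¹)
    nucleophile + acid set free ⇌ protonated nucleophile, settled at all times (K = 470 M⁻¹)
    electrophile + protic impurity → quenched substrate (k = 0.152 M⁻¹ s⁻¹)
    electrophile + product ⇌ idle adduct, settled at all times (K = 1.71 M⁻¹)

The flask gives 51.1% reacted, within tolerance of the forecast, and 78.1% free, which the forecast undershoots by 13 points. The half-life of electrophile by the quench, with the other concentrations held at their charge, is 0.51 min, short against the 3.0 min asked about, and at 3.00 min this flask holds 30.0% of quenched substrate, matching its toll of 30.0%, with 0.015% of the protic impurity left. In the neighbour charged with 0.060 M of protic impurity, the toll comes to 12.0%, and its quenched substrate stands at 12.0%.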